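**Retrosynthetic overview**

1. Endgame: the C12 acid comes from an enal by Pinnick oxidation, and the C8 ester from selective acylation of an all-cis 6,8-diol with a Roche-ester-derived acid.
2. Key disconnection C6–C7: the cyclohexane (C5–C6–C7–C8–C9–C10) is closed by an intramolecular allylboration of a δ-hydroxy aldehyde. The enabling feature is the cis triad on C6/C7/C8: O6, O8 and the C13 methylene of the 2-propenyl group on C7 lie on one ring face, so one boron atom can hold all three (temporary 1,2-oxaborinine, 2,6-dioxa-1-borabicyclo[2.2.2]octene-like transition state).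
3. The hydroxy aldehyde is stored as a δ-lactone (O8–C6), itself closed at C5–C10 by an intramolecular dienolate SN2' alkylation that relays C8 to C10 and C5.
4. C8 comes from a Keck methallylation of an ynal; the Z-allylic chloride from an RCM dihydropyranone; the CH2B unit from a Negishi coupling on a Z-iodoalkene.
5. Ring order: dihydropyranone (temporary), δ-lactone (temporary), oxaborinine (temporary, in the flask), cyclohexane last.

Key step: step 13

Locants used below (elemane numbering): C10 quaternary (CH3 = C14, vinyl = C1=C2), C9H2, C8 (O-acyl), C7 (bearing C11(=C13H2)C12), C6 (OH), C5 (bearing C4(=C3H2)C15H2OH). In the target the CH3, both side chains and both oxygens are on one face (β) and the vinyl group on the other.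

Remark: the cis γ-hydroxy acid of the target is taken to be isolable as drawn (no closure to the 6,12-lactone) when the last step is worked up cold at pH 4–5.

**Route**

Step 1
Reactants: 1 3,3-diethoxyprop-1-yne
Product: 3 4,4-diethoxybut-2-ynal, via lithium acetylide 2 (not isolated)
Conditions: n-BuLi, THF, −78 °C; DMF, −78 to 0 °C; inverse quench into aq. KH2PO4
Reagents that add atoms: N,N-dimethylformamide, CN(C)C=O
Why: Formylation of a lithium acetylide with DMF, the buffered inverse quench releasing the ynal without loss of the acetal; no stereocentre is formed.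

Step 2
Reactants: 3 4,4-diethoxybut-2-ynal; 4 tributyl(2-methylprop-2-en-1-yl)stannane
Product: 5 (4R)-1,1-diethoxy-6-methylhept-6-en-2-yn-4-ol
Conditions: Ti(OiPr)4 (10 mol %), (R)-BINOL (20 mol %), 4 Å MS, CH2Cl2, −20 °C; aq. NaHCO3
Reagents that add atoms: none
Why: Keck asymmetric allylation, in which the (R)-BINOL–titanium Lewis acid should direct the methallyl group to the Re face of the aldehyde and so set C8 (R); the antipodal ligand is available should the sense have to be reversed.

Step 3
Reactants: 5 (4R)-1,1-diethoxy-6-methylhept-6-en-2-yn-4-ol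
Product: 7 (2Z,4R)-1,1-diethoxy-2-iodo-6-methylhepta-2,6-dien-4-ol, via sodium vinylalanate 6 (not isolated)
Conditions: NaAlH2(OCH2CH2OCH3)2, THF, 0 °C; EtOAc; I2, −78 °C; aq. Na2S2O3, aq. KNaC4H4O6
Reagents that add atoms: iodine, II
Why: Hydroxyl-directed trans-hydroalumination of the propargylic alcohol (hydride to C7, aluminium to C11 in a five-membered alkoxyalanate) followed by iodinolysis with retention, which places iodine on C11 cis to C8.

Step 4
Reactants: 7 (2Z,4R)-1,1-diethoxy-2-iodo-6-methylhepta-2,6-dien-4-ol; 8 prop-2-enoyl chloride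
Product: 9 (2Z,4R)-1,1-diethoxy-2-iodo-6-methylhepta-2,6-dien-4-yl prop-2-enoate
Conditions: iPr2NEt, CH2Cl2, −78 to 0 °C
Reagents that add atoms: none
Why: O-Acylation of the secondary alcohol with an acid chloride; the stereocentre is not touched.

Step 5
Reactants: 9 (2Z,4R)-1,1-diethoxy-2-iodo-6-methylhepta-2,6-dien-4-yl prop-2-enoate
Product: 10 (6R)-6-[(1Z)-3,3-diethoxy-2-iodoprop-1-en-1-yl]-4-methyl-5,6-dihydro-2H-pyran-2-one
Conditions: second-generation Grubbs catalyst RuCl2(H2IMes)(PCy3)(=CHPh) (5 mol %), toluene, 80 °C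
Reagents that add atoms: none
Why: Ring-closing metathesis between the acrylate and the 1,1-disubstituted alkene, the ring fixing the Z geometry of C1=C10; the trisubstituted iodoalkene should be inert.

Step 6
Reactants: 10 (6R)-6-[(1Z)-3,3-diethoxy-2-iodoprop-1-en-1-yl]-4-methyl-5,6-dihydro-2H-pyran-2-one
Product: 11 (2Z,5R,6Z)-8,8-diethoxy-7-iodo-3-methylocta-2,6-diene-1,5-diol
Conditions: iBu2AlH (3 equiv), CH2Cl2, −78 to 0 °C; aq. KNaC4H4O6
Reagents that add atoms: none
Why: 1,2-Reduction of the unsaturated lactone by excess aluminium hydride opens the ring to the diol and keeps the Z geometry that the ring imposed.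

Step 7
Reactants: 11 (2Z,5R,6Z)-8,8-diethoxy-7-iodo-3-methylocta-2,6-diene-1,5-diol
Product: 12 (2Z,4R,6Z)-8-chloro-1,1-diethoxy-2-iodo-6-methylocta-2,6-dien-4-ol
Conditions: MsCl, LiCl, 2,4,6-collidine, DMF, 0 °C
Reagents that add atoms: lithium chloride, [Li+].[Cl-]
Why: Chemoselective chlorination of the primary allylic alcohol through its mesylate (chloride displacement without allylic transposition), the secondary C8 hydroxyl being too hindered to be sulfonylated at 0 °C.

Step 8
Reactants: 13 1-[(tert-butyldimethylsilyl)oxy]propan-2-one; 14 triethyl phosphonoacetate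
Product: 15 ethyl (2E)-4-[(tert-butyldimethylsilyl)oxy]-3-methylbut-2-enoate
Conditions: NaH, THF, 0 to 25 °C; E isomer separated by chromatography
Reagents that add atoms: none
Why: Horner–Wadsworth–Emmons olefination of the ketone, expected to favour the E isomer (CH3 cis to the ester), which is needed because that methyl group is the site of γ-deprotonation in step 11.

Step 9
Reactants: 15 ethyl (2E)-4-[(tert-butyldimethylsilyl)oxy]-3-methylbut-2-enoate
Product: 16 (2E)-4-[(tert-butyldimethylsilyl)oxy]-3-methylbut-2-enoic acid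
Conditions: LiOH, THF/MeOH/H2O, 25 °C; 1 M HCl to pH 4
Reagents that add atoms: lithium hydroxide, [Li+].[OH-]
Why: Saponification of the ethyl ester; the primary silyl ether and the alkene geometry should survive aqueous LiOH.

Step 10
Reactants: 12 (2Z,4R,6Z)-8-chloro-1,1-diethoxy-2-iodo-6-methylocta-2,6-dien-4-ol; 16 (2E)-4-[(tert-butyldimethylsilyl)oxy]-3-methylbut-2-enoic acid
Product: 17 (2Z,4R,6Z)-8-chloro-1,1-diethoxy-2-iodo-6-methylocta-2,6-dien-4-yl (2E)-4-[(tert-butyldimethylsilyl)oxy]-3-methylbut-2-enoate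
Conditions: EDC·HCl, DMAP, CH2Cl2, 0 to 25 °C
Reagents that add atoms: none
Why: Carbodiimide (Steglich) esterification of the secondary alcohol; nothing stereogenic changes, and any partial deconjugation of the acyl unit is harmless because both isomers give the same dienolate.

Step 11
Reactants: 17 (2Z,4R,6Z)-8-chloro-1,1-diethoxy-2-iodo-6-methylocta-2,6-dien-4-yl (2E)-4-[(tert-butyldimethylsilyl)oxy]-3-methylbut-2-enoate
Product: 19 (3R,4S,6R)-3-{3-[(tert-butyldimethylsilyl)oxy]prop-1-en-2-yl}-6-[(1Z)-3,3-diethoxy-2-iodoprop-1-en-1-yl]-4-ethenyl-4-methyloxan-2-one, via lithium dienolate 18 (not isolated)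
Conditions: LiN(iPr)2 (1.05 equiv), THF, −78 °C; DMPU, −78 to −30 °C; AcOH quench at −78 °C
Reagents that add atoms: none
Why: Proposed new method: γ-deprotonation of the E-enoate through its lithium-chelated s-cis conformer should give the Z(O)-dienolate 18, whose α-carbon (C5) attacks C10 of the Z-allylic chloride in a chair-like six-membered SN2' array (6-enolendo-exo), expelling chloride from C2 and forming the vinyl group and the δ-lactone in one event. With the C8 alkenyl group equatorial, the Z geometry forces the C1=C2 terminus away from the ring (the alternative rotamer drives C2 into C8), so the vinyl group ends cis to the C8 side chain and CH3 axial, and the dienolate substituent anti to the ring oxygen becomes equatorial, which sets C5. The closest known reaction types are intramolecular ester-enolate SN2' cyclisations to vinylcycloalkanes, deconjugative α-alkylation of 3-methylbut-2-enoate dienolates, and palladium-catalysed lactone-forming allylic alkylations of nucleophiles tethered through the ester oxygen.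

Step 12
Reactants: 19 (3R,4S,6R)-3-{3-[(tert-butyldimethylsilyl)oxy]prop-1-en-2-yl}-6-[(1Z)-3,3-diethoxy-2-iodoprop-1-en-1-yl]-4-ethenyl-4-methyloxan-2-one; 20 2-(iodomethyl)-4,4,5,5-tetramethyl-1,3,2-dioxaborolane
Product: 22 (3R,4S,6R)-3-{3-[(tert-butyldimethylsilyl)oxy]prop-1-en-2-yl}-6-{(1E)-3,3-diethoxy-2-[(4,4,5,5-tetramethyl-1,3,2-dioxaborolan-2-yl)methyl]prop-1-en-1-yl}-4-ethenyl-4-methyloxan-2-one, via zinc reagent 21 (not isolated)
Conditions: 20, Zn dust, THF, 25 °C; then 19, Pd2(dba)3 (2.5 mol %), P(2-furyl)3, THF, 40 °C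
Reagents that add atoms: none
Why: Negishi coupling of the alkenyl iodide with the borylmethylzinc reagent with retention of alkene geometry, which places the CH2B carbon (C13) cis to C8; the lactone does not react with the allylboronate.

Step 13
Reactants: 22 (3R,4S,6R)-3-{3-[(tert-butyldimethylsilyl)oxy]prop-1-en-2-yl}-6-{(1E)-3,3-diethoxy-2-[(4,4,5,5-tetramethyl-1,3,2-dioxaborolan-2-yl)methyl]prop-1-en-1-yl}-4-ethenyl-4-methyloxan-2-one
Product: 26 15-O-(tert-butyldimethylsilyl)-12,12-diethoxyelema-1,3,11(13)-triene-6β,8β-diol (5R,6S,7R,8R,10S), via lactol 23 (not isolated), via oxaborinine aldehyde 24 (not isolated), via cyclic borate 25 (not isolated)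
Conditions: iBu2AlH (1.2 equiv), CH2Cl2, −78 °C; aq. KNaC4H4O6; THF/H2O, 25 to 40 °C; aq. sorbitol, Na2CO3
Reagents that add atoms: none
Why: Proposed new method: the aluminium hydride reduces the lactone to lactol 23, which opens to the δ-hydroxy aldehyde; its 8-OH, held cis to the CH2B carbon by the alkene geometry, should displace pinacol from boron and close the six-membered 1,2-oxaborinine 24, as cis-hydroxyalkenyl pinacolboronates close to oxaboroles. The aldehyde oxygen then binds the same boron and C7 adds to C6 with allyl transposition; the closest known reaction types are intramolecular allylborations of formyl-tethered allylboronates to cyclohexanols and aldehyde allylborations by γ-boryloxy allylboronates from borylative vinyl-epoxide opening, which give 2-alkenyl-1,3-diols. The cyclohexane closes 6-exo on the carbonyl through a 2,6-dioxa-1-borabicyclo[2.2.2]octene-like transition state in which boron is bonded to O8, O6 and C13. Because these three atoms are tied to one boron, O6, C11 and O8 must emerge on the same ring face, so C6 and C7 are both set by the C8 stereocentre through the tether, while C5 and C10 are carried in unchanged; the product is first the bridged borate 25 of the cis-1,3-diol, which is hydrolysed on work-up. The step needs facial selectivity on the allyl unit and regioselectivity for C7 over C13: the covalent B–O8 bond excludes the untethered chair, in which allylic strain would turn O8 away and give the 6,7-bis-epimer, and bonding through C13 would require an eight-membered ring.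

Step 14
Reactants: 27 methyl (2R)-3-hydroxy-2-methylpropanoate
Product: 28 methyl (2R)-3-[(tert-butyldimethylsilyl)oxy]-2-methylpropanoate
Conditions: TBSCl, imidazole, DMF, 25 °C
Reagents that add atoms: tert-butyldimethylsilyl chloride, CC(C)(C)[Si](C)(C)Cl
Why: Silylation of the primary alcohol of the Roche ester; the α-stereocentre is not involved.

Step 15
Reactants: 28 methyl (2R)-3-[(tert-butyldimethylsilyl)oxy]-2-methylpropanoate
Product: 29 (2R)-3-[(tert-butyldimethylsilyl)oxy]-2-methylpropanoic acid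
Conditions: LiOH, THF/MeOH/H2O, 0 °C; 1 M HCl to pH 4
Reagents that add atoms: lithium hydroxide, [Li+].[OH-]
Why: Saponification at low temperature, conditions under which β-silyloxy-α-methyl esters are normally hydrolysed without epimerisation or β-elimination.

Step 16
Reactants: 26 15-O-(tert-butyldimethylsilyl)-12,12-diethoxyelema-1,3,11(13)-triene-6β,8β-diol; 29 (2R)-3-[(tert-butyldimethylsilyl)oxy]-2-methylpropanoic acid
Product: 30 8-O-[(2R)-3-(tert-butyldimethylsilyloxy)-2-methylpropanoyl] ester of diol 26 (5R,6S,7S,8R,10S)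
Conditions: 29, 2,4,6-trichlorobenzoyl chloride, Et3N, THF; then 26, DMAP, toluene, 25 °C
Reagents that add atoms: none
Why: Yamaguchi esterification; of the two axial hydroxyls, O8 has one CH2 neighbour whereas O6 lies between two branched carbons, so the mixed anhydride should acylate O8 only.

Step 17
Reactants: 30 8-O-[(2R)-3-(tert-butyldimethylsilyloxy)-2-methylpropanoyl] ester of diol 26
Product: 31 6β,15-dihydroxy-8β-[(2R)-3-hydroxy-2-methylpropanoyloxy]elema-1,3,11(13)-trien-12-al (5R,6S,7S,8R,10S)
Conditions: AcOH/THF/H2O (3:1:1), 40 °C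
Reagents that add atoms: water, O
Why: Mild acid hydrolysis cleaves both primary silyl ethers and the allylic diethyl acetal while the ester and the alkenes are retained; the enal may equilibrate with its cyclic hemiacetal on O6, which does not interfere with the next step.

Step 18
Reactants: 31 6β,15-dihydroxy-8β-[(2R)-3-hydroxy-2-methylpropanoyloxy]elema-1,3,11(13)-trien-12-al
Product: 32 6β,15-dihydroxy-8β-[(2R)-3-hydroxy-2-methylpropanoyloxy]elema-1,3,11(13)-trien-12-oic acid (5R,6S,7S,8R,10S; CNP0462645.2)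
Conditions: NaClO2, NaH2PO4, 2-methylbut-2-ene, t-BuOH/H2O, 0 °C; cold extraction at pH 4–5
Reagents that add atoms: sodium chlorite, [Na+].[O-]Cl=O
Why: Pinnick oxidation of the enal to the acrylic acid with an alkene scavenger for hypochlorite; alcohols, the ester and the three alkenes should be untouched, and no stereocentre is affected.

**Compound list**

1 | 3,3-diethoxyprop-1-yne | C#CC(OCC)OCC | starting material
2 | lithium 3,3-diethoxyprop-1-yn-1-ide | [Li]C#CC(OCC)OCC | intermediate
3 | 4,4-diethoxybut-2-ynal | O=CC#CC(OCC)OCC | intermediate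
4 | tributyl(2-methylprop-2-en-1-yl)stannane | CC(=C)C[Sn](CCCC)(CCCC)CCCC | starting material
5 | (4R)-1,1-diethoxy-6-methylhept-6-en-2-yn-4-ol | CC(=C)C[C@@H](O)C#CC(OCC)OCC | intermediate
6 | sodium cyclic alkoxy(vinyl)alanate from 5 (Al on C11, O–Al chelate, two 2-methoxyethoxy ligands) | [Na+].CC(=C)C[C@H]1O[Al-](OCCOC)(OCCOC)C(C(OCC)OCC)=C1 | intermediate
7 | (2Z,4R)-1,1-diethoxy-2-iodo-6-methylhepta-2,6-dien-4-ol | CC(=C)C[C@@H](O)/C=C(\I)C(OCC)OCC | intermediate
8 | prop-2-enoyl chloride | C=CC(Cl)=O | starting material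
9 | (2Z,4R)-1,1-diethoxy-2-iodo-6-methylhepta-2,6-dien-4-yl prop-2-enoate | C=CC(=O)O[C@H](CC(C)=C)/C=C(\I)C(OCC)OCC | intermediate
10 | (6R)-6-[(1Z)-3,3-diethoxy-2-iodoprop-1-en-1-yl]-4-methyl-5,6-dihydro-2H-pyran-2-one | O=C1C=C(C)C[C@H](/C=C(\I)C(OCC)OCC)O1 | intermediate
11 | (2Z,5R,6Z)-8,8-diethoxy-7-iodo-3-methylocta-2,6-diene-1,5-diol | OC/C=C(/C)C[C@@H](O)/C=C(\I)C(OCC)OCC | intermediate
12 | (2Z,4R,6Z)-8-chloro-1,1-diethoxy-2-iodo-6-methylocta-2,6-dien-4-ol | ClC/C=C(/C)C[C@@H](O)/C=C(\I)C(OCC)OCC | intermediate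
13 | 1-[(tert-butyldimethylsilyl)oxy]propan-2-one | CC(=O)CO[Si](C)(C)C(C)(C)C | starting material
14 | triethyl phosphonoacetate | CCOC(=O)CP(=O)(OCC)OCC | starting material
15 | ethyl (2E)-4-[(tert-butyldimethylsilyl)oxy]-3-methylbut-2-enoate | CCOC(=O)/C=C(\C)CO[Si](C)(C)C(C)(C)C | intermediate
16 | (2E)-4-[(tert-butyldimethylsilyl)oxy]-3-methylbut-2-enoic acid | OC(=O)/C=C(\C)CO[Si](C)(C)C(C)(C)C | intermediate
17 | (2Z,4R,6Z)-8-chloro-1,1-diethoxy-2-iodo-6-methylocta-2,6-dien-4-yl (2E)-4-[(tert-butyldimethylsilyl)oxy]-3-methylbut-2-enoate | ClC/C=C(/C)C[C@@H](OC(=O)/C=C(\C)CO[Si](C)(C)C(C)(C)C)/C=C(\I)C(OCC)OCC | intermediate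
18 | lithium Z(O)-dienolate of 17 (C4 cis to O–Li, exocyclic C4=C3H2) | [Li+].ClC/C=C(/C)C[C@@H](O/C([O-])=C/C(=C)CO[Si](C)(C)C(C)(C)C)/C=C(\I)C(OCC)OCC | intermediate
19 | (3R,4S,6R)-3-{3-[(tert-butyldimethylsilyl)oxy]prop-1-en-2-yl}-6-[(1Z)-3,3-diethoxy-2-iodoprop-1-en-1-yl]-4-ethenyl-4-methyloxan-2-one | C=C[C@]1(C)C[C@H](/C=C(\I)C(OCC)OCC)OC(=O)[C@H]1C(=C)CO[Si](C)(C)C(C)(C)C | intermediate
20 | 2-(iodomethyl)-4,4,5,5-tetramethyl-1,3,2-dioxaborolane | CC1(C)OB(CI)OC1(C)C | starting material
21 | iodo[(4,4,5,5-tetramethyl-1,3,2-dioxaborolan-2-yl)methyl]zinc | CC1(C)OB(C[Zn]I)OC1(C)C | intermediate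
22 | (3R,4S,6R)-3-{3-[(tert-butyldimethylsilyl)oxy]prop-1-en-2-yl}-6-{(1E)-3,3-diethoxy-2-[(4,4,5,5-tetramethyl-1,3,2-dioxaborolan-2-yl)methyl]prop-1-en-1-yl}-4-ethenyl-4-methyloxan-2-one | C=C[C@]1(C)C[C@H](/C=C(\CB2OC(C)(C)C(C)(C)O2)C(OCC)OCC)OC(=O)[C@H]1C(=C)CO[Si](C)(C)C(C)(C)C | intermediate
23 | lactol of 22 (oxan-2-ol, both anomers) | C=C[C@]1(C)C[C@H](/C=C(\CB2OC(C)(C)C(C)(C)O2)C(OCC)OCC)OC(O)[C@H]1C(=C)CO[Si](C)(C)C(C)(C)C | intermediate
24 | open δ-hydroxy aldehyde held as its cyclic hemiboronate: C8–O–B(OH)–C13H2 in a 2-hydroxy-3,6-dihydro-2H-1,2-oxaborinine, C6 as free aldehyde | C=C[C@](C)(C[C@H]1OB(O)CC(C(OCC)OCC)=C1)[C@@H](C=O)C(=C)CO[Si](C)(C)C(C)(C)C | intermediate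
25 | bridged borate (B–OH) of the 6β,8β-diol 26 | C=C[C@]1(C)C[C@H]2OB(O)O[C@@H]([C@H]1C(=C)CO[Si](C)(C)C(C)(C)C)[C@@H]2C(=C)C(OCC)OCC | intermediate
26 | 15-O-(tert-butyldimethylsilyl)-12,12-diethoxyelema-1,3,11(13)-triene-6β,8β-diol (5R,6S,7R,8R,10S; CH3, both side chains and both OH on one face) | C=C[C@]1(C)C[C@@H](O)[C@@H](C(=C)C(OCC)OCC)[C@@H](O)[C@H]1C(=C)CO[Si](C)(C)C(C)(C)C | intermediate
27 | methyl (2R)-3-hydroxy-2-methylpropanoate | COC(=O)[C@H](C)CO | starting material
28 | methyl (2R)-3-[(tert-butyldimethylsilyl)oxy]-2-methylpropanoate | COC(=O)[C@H](C)CO[Si](C)(C)C(C)(C)C | intermediate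
29 | (2R)-3-[(tert-butyldimethylsilyl)oxy]-2-methylpropanoic acid | OC(=O)[C@H](C)CO[Si](C)(C)C(C)(C)C | intermediate
30 | 8-O-[(2R)-3-(tert-butyldimethylsilyloxy)-2-methylpropanoyl] ester of diol 26 (5R,6S,7S,8R,10S) | C=C[C@]1(C)C[C@@H](OC(=O)[C@H](C)CO[Si](C)(C)C(C)(C)C)[C@@H](C(=C)C(OCC)OCC)[C@@H](O)[C@H]1C(=C)CO[Si](C)(C)C(C)(C)C | intermediate
31 | 6β,15-dihydroxy-8β-[(2R)-3-hydroxy-2-methylpropanoyloxy]elema-1,3,11(13)-trien-12-al (5R,6S,7S,8R,10S) | C=C[C@]1(C)C[C@@H](OC(=O)[C@H](C)CO)[C@@H](C(=C)C=O)[C@@H](O)[C@H]1C(=C)CO | intermediate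
32 | 6β,15-dihydroxy-8β-[(2R)-3-hydroxy-2-methylpropanoyloxy]elema-1,3,11(13)-trien-12-oic acid (5R,6S,7S,8R,10S) | C=C[C@]1(C)C[C@@H](OC(=O)[C@H](C)CO)[C@@H](C(=C)C(=O)O)[C@@H](O)[C@H]1C(=C)CO | target

Total step count: 18. Longest linear sequence: 14 steps (1–7, 10–13, 16–18).

**Steps most likely to fail**

Step 13 (Proposed new method). The 8-OH may not displace pinacol from boron, so that allyl transfer runs through an untethered chair with loss of facial control, or the strained bicyclic transition state may not be reached and the lactol simply persists. The fallback closes the same bond by a hydroxyl-chelated indium Barbier reaction, a known aqueous allylation in which a free hydroxyl beside the allyl unit binds the metal. It sets out from iodide 19: Stille coupling with tributyl(hydroxymethyl)stannane (Pd(PPh3)4, dioxane, 90 °C) should give the allylic alcohol lactone F1, CBr4/PPh3 at 0 °C the allylic bromide lactone F2, and iBu2AlH at −78 °C the bromo lactol F3. Indium powder in THF/H2O should then form the allylindium, held by O8 and the aldehyde oxygen, and close C6–C7 to come back to diol 26.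

Step 11 (Proposed new method). The dienolate may be lost by proton exchange with the product lactone (epimerisation at C5), by intermolecular alkylation, or by reaction through the wrong enolate geometry. The fallback makes the C5–C10 bond by an Ireland–Claisen rearrangement, which is known for allylic 3-methylbut-2-enoates. It sets out from diol 11: EDC/DMAP esterification of the primary allylic hydroxyl with acid 16 at 0 °C should give the mono-ester F4, and Et3SiCl/imidazole its C8 silyl ether F5. LiN(iPr)2/Me3SiCl (THF, −78 to 25 °C) generates the same Z(O)-dienolate as its silyl ketene acetal, and the chair rearrangement of the Z-allyl unit should give the acid F6 with the required C5/C10 relative configuration. The face relative to C8 is not controlled by the substrate, so the diastereomer is separated or a chiral boron enolate is used. HF·pyridine then removes the triethylsilyl group and EDC closes the δ-lactone, coming back to 19.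

Step 16. The mixed anhydride may acylate O6 as well as O8, or both. The fallback moves the differentiation to the protecting-group level. It sets out from diol 26: Et3SiOTf/2,6-lutidine should give the bis-silyl ether F7, and PPTS in EtOH at 0 °C should cleave only the less shielded C8 ether to give the mono-silyl ether F8. The same Yamaguchi coupling with 29 gives the ester F9, and the AcOH/THF/H2O treatment of step 17 removes all three silyl groups and the acetal, coming back to 31.

**Further compounds**

F1 | step 13 | (3R,4S,6R)-3-{3-[(tert-butyldimethylsilyl)oxy]prop-1-en-2-yl}-6-[(1E)-3,3-diethoxy-2-(hydroxymethyl)prop-1-en-1-yl]-4-ethenyl-4-methyloxan-2-one | C=C[C@]1(C)C[C@H](/C=C(\CO)C(OCC)OCC)OC(=O)[C@H]1C(=C)CO[Si](C)(C)C(C)(C)C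
F2 | step 13 | allylic bromide corresponding to F1 (CH2Br cis to C8) | C=C[C@]1(C)C[C@H](/C=C(\CBr)C(OCC)OCC)OC(=O)[C@H]1C(=C)CO[Si](C)(C)C(C)(C)C
F3 | step 13 | lactol of F2 (oxan-2-ol, both anomers) | C=C[C@]1(C)C[C@H](/C=C(\CBr)C(OCC)OCC)OC(O)[C@H]1C(=C)CO[Si](C)(C)C(C)(C)C
F4 | step 11 | (2Z,5R,6Z)-8,8-diethoxy-5-hydroxy-7-iodo-3-methylocta-2,6-dien-1-yl (2E)-4-[(tert-butyldimethylsilyl)oxy]-3-methylbut-2-enoate | O=C(/C=C(\C)CO[Si](C)(C)C(C)(C)C)OC/C=C(/C)C[C@@H](O)/C=C(\I)C(OCC)OCC
F5 | step 11 | 5-O-triethylsilyl ether of F4 | O=C(/C=C(\C)CO[Si](C)(C)C(C)(C)C)OC/C=C(/C)C[C@@H](O[Si](CC)(CC)CC)/C=C(\I)C(OCC)OCC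
F6 | step 11 | Ireland–Claisen acid: C6 carboxylic acid with C5 (R) bearing the silyloxy-propenyl group, C10 (S) bearing CH3 and vinyl, C8 (R) triethylsilyl ether, Z-iodoalkene | OC(=O)[C@H]([C@](C)(C=C)C[C@@H](O[Si](CC)(CC)CC)/C=C(\I)C(OCC)OCC)C(=C)CO[Si](C)(C)C(C)(C)C
F7 | step 16 | 6,8-bis-O-triethylsilyl ether of diol 26 | C=C[C@]1(C)C[C@@H](O[Si](CC)(CC)CC)[C@@H](C(=C)C(OCC)OCC)[C@@H](O[Si](CC)(CC)CC)[C@H]1C(=C)CO[Si](C)(C)C(C)(C)C
F8 | step 16 | 6-O-triethylsilyl ether of diol 26 (8-OH free) | C=C[C@]1(C)C[C@@H](O)[C@@H](C(=C)C(OCC)OCC)[C@@H](O[Si](CC)(CC)CC)[C@H]1C(=C)CO[Si](C)(C)C(C)(C)C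
F9 | step 16 | 6-O-triethylsilyl ether of ester 30 | C=C[C@]1(C)C[C@@H](OC(=O)[C@H](C)CO[Si](C)(C)C(C)(C)C)[C@@H](C(=C)C(OCC)OCC)[C@@H](O[Si](CC)(CC)CC)[C@H]1C(=C)CO[Si](C)(C)C(C)(C)C
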